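## Structural features

- The target is a cyclohex-2-en-1-one (C1 carbonyl, C2=C3, C4H2, C5, C6H2). C5 carries a tertiary hydroxyl and an unbranched, unfunctionalised nonadecyl chain (C1'–C19') joined through the C5–C1' bond.
- C5 is the only stereocentre and has no stereogenic neighbours. The CIP order is OH > C6 > C4 > C1', which makes it S.
- Its two ring arms are almost identical: C4 and C6 are both CH2 groups and differ only one atom further on (alkene carbon C3 against carbonyl carbon C1).
- The real difficulty is therefore to obtain a fully substituted carbinol carbon as a single enantiomer when its configuration is defined only by this remote difference and the long chain offers no handle.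
- The C5 hydroxyl is β to the ketone through C6. Acid or strong base can dehydrate it, and the resulting dienone tautomerises irreversibly to a phenol; retro-aldol opening threatens under strong base.
- The enone would not survive hydrogenation, ylides or organometallic reagents, so the chain must be attached and saturated before the enone is unveiled, and the last steps must be mild.
- The key step exploits the fact that ring C1–C6, the C5 tertiary hydroxyl in the correct absolute configuration, and oxygen at C1, C2 and C3 are all present in (−)-quinic acid. Its carboxyl carbon sits on C5 and becomes C1', and its lactone geometry tells the C1 arm from the C3 arm.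

## Logic of the disconnections

**14 ⇒ 12 (through 13).** The C2=C3 π bond is traced back to a C3–O bond and a C2–H bond, that is, to a β-hydroxy ketone. Cutting here lets the enone appear in the very last operation, so the dehydration-prone β-hydroxy enone is never carried through further chemistry. The forward step must activate the secondary C3 hydroxyl beside the tertiary C5 hydroxyl and must stop after one elimination.

**12 ⇒ 11.** The C2–H bond is traced back to a C2–O bond that belongs to a cyclic acetal spanning C2 and C3. The two oxygens then form a cis-diol under a single protecting group, and the ketone itself is the handle for removing the α-oxygen. This saves a separate protecting group at the C1 oxygen and a separate diol-to-alkene sequence. The forward step needs a reductant that delivers electrons to the ketone, breaks only the α C–O bond and leaves the product ketone alone.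

**11 ⇒ 10.** The C1=O bond is traced back to the secondary C1–OH. This hydroxyl is the only secondary alcohol in 10, so no selectivity problem arises. The oxidant must be non-basic because 11 is both a β-hydroxy and a β-alkoxy ketone.

**10 ⇒ 9.** The C1'–C2' single bond is traced back to a double bond. This places an olefination at the one position where the chain meets the ring. The forward hydrogenation must not cleave the allylic tertiary C–O bond.

**9 ⇒ 3 + 7.** The C1'=C2' bond is cut. This separates a C18 unit from a ring fragment in which C1' is a masked aldehyde, tied as a lactol to the oxygen that will become the ketone. The gain is the largest of the route: the whole chain is removed and what remains is a chiral-pool carbocycle with every ring atom and the stereocentre in place. The forward step must open the lactol, tolerate two free hydroxyls and leave the acetal untouched.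

**7 ⇒ 6 ⇒ 4 + 5.** The P=C bond is traced back to a P–C single bond and then cut. Both partners are commodity chemicals; the forward steps are a quaternisation and a deprotonation.

**3 ⇒ 2.** The lactol C–H bond is traced back to the lactone carbonyl. The forward reduction must stop at the hemiacetal.

**2 ⇒ 1.** The lactone C–O bond and the two acetal C–O bonds are cut. In 1 only one hydroxyl is cis to the carboxyl group and only one 1,2-diol is cis, so one acid-catalysed operation sorts the four hydroxyls into three roles. No stereocentre is made anywhere in the route.

## Other disconnections considered

**Alternative 1:** The cut removes C1–C2 and C3–C4 together. C2 and C3 come from acetylene A2, and the other four ring carbons come from the achiral 3-nonadecyl-3-(triethylsilyloxy)cyclobutanone A1.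

- Forward key step: a zerovalent nickel catalyst with a chiral phosphine ligand would couple the carbonyl group of A1 with A2 to an oxanickelacyclopentene. β-Carbon elimination would break one of the two enantiotopic C(=O)–CH2 bonds, and reductive elimination would close the six-membered ring to the silyl ether A3 of the target.
- In favour: ring, enone and stereocentre arise in one catalytic operation, A3 is one desilylation from 14, and the sequence would be shorter than the chosen one. On convergence and step economy this plan is the better one.
- Against, on structure: the breaking bond lies two bonds from the stereocentre, and the ligand has only a silyloxy group and a flexible alkyl chain to tell apart, so high enantioselectivity cannot be assumed.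
- Against, on mechanism: A2 tends to oligomerise on zerovalent nickel, and insertions of this kind are normally run with internal alkynes. The alkylnickel formed by β-carbon elimination carries the silyloxy group in the β-position, so β-oxygen elimination competes with ring closure.
- Comparison: the chosen plan imports C5 with fixed configuration from 1 and never makes or breaks a bond at it, whereas this plan stakes the absolute configuration on an untested desymmetrisation. Both plans must finish next to a dehydration-prone β-oxygenated ketone (desilylation of A3 against step 8) and are equals on that point.

**Alternative 2:** The cut is the C5–O bond, traced back to an epoxide across C4 and C5.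

- Forward key step: the achiral 7-nonadecyl-1,4-dioxaspiro[4.5]dec-7-ene A4 would be epoxidised on one face by a dioxirane generated from a chiral ketone, giving A5.
- Onward from A5: opening at C4 with retention of the C5–O bond, release of the ketone and introduction of C2=C3. One way is selenide opening, selenoxide elimination to the C3=C4 allylic alcohol, ketal hydrolysis and migration of the double bond into conjugation.
- In favour: chirality comes from a catalyst, either enantiomer is within reach, no surplus chiral-pool oxygen has to be removed, and the step count is similar to or slightly below that of the chosen plan. On these points it is the equal or the better.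
- Against: A4 must be made by deconjugative ketalisation, which tends to give double-bond isomers. The alkene is a 1-alkylcyclohexene whose faces differ only through the ring CH2 groups, so facial selectivity may fall short of a single enantiomer, whereas the chosen plan takes C5 enantiopure from 1. The late steps put a tertiary allylic alcohol through acidic hydrolysis and double-bond migration, conditions that favour ionisation and aromatisation.
- Comparison: the epoxidation itself should be about as dependable as the olefination of step 4. The weakness of this plan lies after its key step, not in it.

**Alternative 3:** The cut is the C5–C1' bond.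

- Forward key step: (S)-malic acid A6 is converted into its cis pivalaldehyde acetal A7. The dianion of A7 (lithium enolate plus carboxylate) would be alkylated by nonadecyl triflate A8 on the face opposite the tert-butyl group, giving A9.
- In favour: like the chosen plan it takes the stereocentre from an inexpensive chiral-pool acid, and acetal-controlled alkylation is a dependable way to a fully substituted carbinol carbon, with the whole chain attached in one step. On stereochemical security the two plans are equals.
- Against, on mechanism: the enolate is hindered and thermally labile, and the electrophile is an unactivated long-chain one.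
- Against, on structure: none of the carbocycle exists yet. With retention from A6, the acetic acid arm of A9 must become C4–C3 and the former dioxolanone carbonyl carbon must become C6. That carbon therefore has to be reduced to a methylene group and then bonded to C1 next to the quaternary centre (for example through the terminal epoxide). C1 and C2 must be added and the ring closed, for instance by ring-closing metathesis. This is roughly eight to ten operations after A9.
- Comparison: the chosen plan starts with the six-membered ring and all its oxygen in place and only removes functionality, so it is clearly shorter. This plan is the better only in that it removes no surplus oxygen and needs no samarium reagent.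

Key step: step 4

Assumption: the tertiary hydroxyl is carried unprotected through the whole route, so the olefination uses an excess of ylide, two equivalents of which act as base; a check of atom counts and configuration shows that the precursor and the product of the key step need no structural correction (lactone to the only hydroxyl cis to the carboxyl group, acetonide on the only cis-diol, C18 ylide plus the former carboxyl carbon giving the C19 chain, C5 coming out S).

## Route

Step 1
Reactants: 1 (−)-quinic acid
Product: 2 3,4-O-isopropylidenequinic acid 1,5-lactone (quinic numbering; lactone from the carboxyl group to the C5 hydroxyl cis to it; acetonide on the cis C3/C4 diol; tertiary C1 hydroxyl free; configuration of 1 at every ring carbon)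
Conditions: Me2C(OMe)2, TsOH·H2O (cat.), acetone, reflux
Reagents that add atoms: 2,2-dimethoxypropane, COC(C)(C)OC
Why: Acid-catalysed transketalisation protects the only cis-1,2-diol as a five-membered acetonide, and the single hydroxyl cis to the carboxyl group lactonises in the same pot; no stereocentre is touched.

Step 2
Reactants: 2 3,4-O-isopropylidenequinic acid 1,5-lactone
Product: 3 lactol of 2 (lactone carbonyl reduced to CH–OH; both anomers; other centres unchanged)
Conditions: i-Bu2AlH (2.2 equiv), CH2Cl2, −78 °C; then aq. potassium sodium tartrate
Reagents that add atoms: none
Why: Partial hydride reduction of a lactone: the first equivalent is consumed by the tertiary hydroxyl, the second gives an aluminium hemiacetal that is stable at −78 °C and held in the bicyclic frame, so reduction should stop at the lactol.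

Step 3
Reactants: 4 1-bromooctadecane; 5 triphenylphosphine
Product: 6 octadecyltriphenylphosphonium bromide
Conditions: MeCN, reflux
Reagents that add atoms: none
Why: SN2 quaternisation of a triarylphosphine by an unhindered primary alkyl bromide.

Step 4
Reactants: 3 lactol of 2; 6 octadecyltriphenylphosphonium bromide
Product: 9 1-[(1Z)-nonadec-1-en-1-yl]-3,4-O-isopropylidenecyclohexane-1,3,4,5-tetrol (quinic numbering; free hydroxyls at C1/C5), via octadecylidenetriphenylphosphorane 7 (not isolated), via ring-opened hydroxy aldehyde 8 (not isolated)
Conditions: 6 (3.5 equiv), NaN(SiMe3)2 (3.4 equiv), THF, 0 °C; then 3, −78 °C → rt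
Reagents that add atoms: none
Why: Wittig olefination of a lactol with a non-stabilised phosphorus ylide, a well-established reaction type. Two equivalents of 7 first remove the lactol and tertiary hydroxyl protons (reverting to 6), the lactol alkoxide opens to the aldehyde 8, and a further equivalent of 7 adds to the aldehyde by [2+2] cycloaddition to an oxaphosphetane whose cycloreversion expels Ph3P=O and leaves the C1'=C2' bond. No ring is closed; instead the bridging C–O bond of the lactol is released, which frees the quinic C5 hydroxyl that becomes the ketone oxygen. No stereocentre is created: the carbinol carbon next to the aldehyde is fully substituted and cannot epimerise, and the other ring centres are untouched. The early, kinetically controlled transition state of the unstabilised ylide should favour the Z alkene, but the geometry is irrelevant because step 5 saturates the bond. The selectivity that matters is the distinction of the two near-identical ring arms, and the substrate secures it by geometry: only the hydroxyl cis to the former carboxyl carbon could be tied into the lactol, so only that oxygen is unmasked while the cis-diol on the other arm stays as an acetonide that is inert to ylide and base. The excess of ylide makes up for the two acidic hydroxyls.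

Step 5
Reactants: 9 1-[(1Z)-nonadec-1-en-1-yl]-3,4-O-isopropylidenecyclohexane-1,3,4,5-tetrol
Product: 10 1-nonadecyl-3,4-O-isopropylidenecyclohexane-1,3,4,5-tetrol (quinic numbering; 1-OH, 3-O and 4-O on one face, 5-OH on the other)
Conditions: H2 (1 atm), Pt/C (5%), EtOAc, rt
Reagents that add atoms: none
Why: Heterogeneous catalytic hydrogenation of a 1,2-disubstituted alkene; platinum in a neutral aprotic solvent limits hydrogenolysis of the allylic tertiary C–O bond, and the acetonide and both alcohols are inert.

Step 6
Reactants: 10 1-nonadecyl-3,4-O-isopropylidenecyclohexane-1,3,4,5-tetrol
Product: 11 (2R,3R,5S)-5-hydroxy-2,3-(isopropylidenedioxy)-5-nonadecylcyclohexan-1-one (cis-fused acetonide on the face of the tertiary hydroxyl)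
Conditions: Dess–Martin periodinane, NaHCO3, CH2Cl2, 0 °C → rt
Reagents that add atoms: none
Why: Hypervalent-iodine oxidation of the only secondary alcohol; the tertiary alcohol cannot be oxidised, and the buffered, base-free medium protects the β-hydroxy and β-alkoxy ketone from E1cB elimination.

Step 7
Reactants: 11 (2R,3R,5S)-5-hydroxy-2,3-(isopropylidenedioxy)-5-nonadecylcyclohexan-1-one
Product: 12 (3R,5S)-3,5-dihydroxy-5-nonadecylcyclohexan-1-one (the two hydroxyls cis)
Conditions: SmI2 (2.2 equiv), THF/MeOH, −78 °C; then aq. NH4Cl
Reagents that add atoms: none
Why: Reductive cleavage of an α-alkoxy ketone by divalent samarium: two single-electron transfers to the ketone expel the α-oxygen at C2, the hemiketal alkoxide so formed loses acetone to free the C3 hydroxyl, and methanol protonates the trivalent samarium enolate; C3 and C5 are not touched, and low temperature with limited reagent should spare the product ketone.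

Step 8
Reactants: 12 (3R,5S)-3,5-dihydroxy-5-nonadecylcyclohexan-1-one
Product: 14 (S)-5-hydroxy-5-nonadecylcyclohex-2-en-1-one, via 3-O-mesylate of the diol ketone 13 (not isolated)
Conditions: MsCl (1.1 equiv), Et3N (3 equiv), CH2Cl2, −20 → 0 °C
Reagents that add atoms: methanesulfonyl chloride, CS(=O)(=O)Cl (its atoms are in 13 only and leave again on elimination)
Why: Sulfonylation of the less hindered secondary hydroxyl followed by E1cB elimination of the β-mesyloxy ketone through the C2 enolate gives the conjugated C2=C3 bond; the hindered tertiary hydroxyl should stay unactivated with one equivalent at low temperature, and C5 is not involved.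

## Compound list

1 | (−)-quinic acid | C1[C@H]([C@H]([C@@H](C[C@@]1(C(=O)O)O)O)O)O | starting material
2 | 3,4-O-isopropylidenequinic acid 1,5-lactone | C1[C@H]([C@H]([C@@H](C[C@@]1(C3=O)O)O3)O2)OC(C)(C)2 | intermediate
3 | lactol of 2 (both anomers) | C1[C@H]([C@H]([C@@H](C[C@@]1(C3O)O)O3)O2)OC(C)(C)2 | intermediate
4 | 1-bromooctadecane | CCCCCCCCCCCCCCCCCCBr | starting material
5 | triphenylphosphine | c1ccc(cc1)P(c1ccccc1)c1ccccc1 | starting material
6 | octadecyltriphenylphosphonium bromide | CCCCCCCCCCCCCCCCCC[P+](c1ccccc1)(c1ccccc1)c1ccccc1.[Br-] | intermediate
7 | octadecylidenetriphenylphosphorane | CCCCCCCCCCCCCCCCCC=P(c1ccccc1)(c1ccccc1)c1ccccc1 | intermediate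
8 | ring-opened hydroxy aldehyde form of 3 | C1[C@H]([C@H]([C@@H](C[C@@]1(C=O)O)O)O2)OC(C)(C)2 | intermediate
9 | 1-[(1Z)-nonadec-1-en-1-yl]-3,4-O-isopropylidenecyclohexane-1,3,4,5-tetrol (quinic numbering) | C1[C@H]([C@H]([C@@H](C[C@@]1(/C=C\CCCCCCCCCCCCCCCCC)O)O)O2)OC(C)(C)2 | intermediate
10 | 1-nonadecyl-3,4-O-isopropylidenecyclohexane-1,3,4,5-tetrol (quinic numbering) | C1[C@H]([C@H]([C@@H](C[C@@]1(CCCCCCCCCCCCCCCCCCC)O)O)O2)OC(C)(C)2 | intermediate
11 | (2R,3R,5S)-5-hydroxy-2,3-(isopropylidenedioxy)-5-nonadecylcyclohexan-1-one | C1[C@H]([C@H](C(=O)C[C@@]1(CCCCCCCCCCCCCCCCCCC)O)O2)OC(C)(C)2 | intermediate
12 | (3R,5S)-3,5-dihydroxy-5-nonadecylcyclohexan-1-one | C1[C@H](CC(=O)C[C@@]1(CCCCCCCCCCCCCCCCCCC)O)O | intermediate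
13 | 3-O-methanesulfonate of 12 | C1[C@H](CC(=O)C[C@@]1(CCCCCCCCCCCCCCCCCCC)O)OS(C)(=O)=O | intermediate
14 | (S)-5-hydroxy-5-nonadecylcyclohex-2-en-1-one (CNP0103007.1) | CCCCCCCCCCCCCCCCCCC[C@]1(O)CC=CC(=O)C1 | target

## Step count and least certain steps

Total step count: 8. Longest linear sequence: 7 (steps 1, 2, 4, 5, 6, 7, 8 from 1); step 3 is a one-step side branch.

**Step 4 (key step).**
- What may go wrong: slow or incomplete olefination. The aldehyde is released only by opening of a bridged lactol alkoxide and sits next to a fully substituted, negatively charged carbinol carbon. Long exposure of the open form to excess strong base could allow an α-ketol-type ring expansion or hydride-transfer side reactions.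
- Fallback, from 2 back to 9: the substrate is changed so that the aldehyde is no longer an α-oxido aldehyde.
  - The tertiary hydroxyl of 2 is capped (Et3SiOTf, 2,6-lutidine, CH2Cl2) to give the triethylsilyl ether of the lactone F1.
  - F1 is reduced (i-Bu2AlH, −78 °C) to the silylated lactol F2.
  - F2 is olefinated with 7 (only one acidic proton remains) to the silyl ether of the Z-alkene F3.
  - The silyl group is removed with Bu4NF in THF, which returns the route to 9.

**Step 7.**
- What may go wrong: over-reduction of the ketone. The β-hydroxyl can chelate samarium and assist delivery of further electrons, which would erase the distinction between the C1 and C3 oxygens. Incomplete C–O scission is also possible if the α C–O bond cannot align with the ketyl.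
- Fallback, from 10 to 14: the α-oxygenated ketone is avoided and the alkene is made before the ketone.
  - The secondary hydroxyl of 10 is benzoylated (BzCl, pyridine, 0 °C) to the monobenzoate F4.
  - The acetonide is hydrolysed (80% aq. AcOH, 40 °C) to the triol benzoate F5.
  - The cis-diol is closed with 1,1'-thiocarbonyldiimidazole (toluene, 80 °C) to the cyclic thiocarbonate F6.
  - Corey–Winter elimination in hot P(OMe)3 gives the cyclohexene benzoate F7.
  - Methanolysis (K2CO3, MeOH) gives (1R,5S)-5-nonadecylcyclohex-2-ene-1,5-diol F8.
  - The allylic secondary alcohol is oxidised with MnO2 (CH2Cl2, rt) to 14.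

**Step 8.**
- What may go wrong: competing sulfonylation of the tertiary hydroxyl by the unselective sulfene, followed by a second elimination and aromatisation. This would destroy the only stereocentre.
- Fallback, from 12 to 14: activation is changed from sulfonylation to acylation, which cannot reach the tertiary hydroxyl, and is separated from the elimination.
  - 12 is acetylated at the secondary hydroxyl only (Ac2O, pyridine, 0 °C, no acylation catalyst) to the isolable β-acetoxy ketone F9.
  - F9 is eliminated with DBU in CH2Cl2 at 0 °C to 14.

## Further compounds

F1 | step 4 | 1-O-triethylsilyl ether of 2 | C1[C@H]([C@H]([C@@H](C[C@@]1(C3=O)O[Si](CC)(CC)CC)O3)O2)OC(C)(C)2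
F2 | step 4 | 1-O-triethylsilyl ether of lactol 3 (both anomers) | C1[C@H]([C@H]([C@@H](C[C@@]1(C3O)O[Si](CC)(CC)CC)O3)O2)OC(C)(C)2
F3 | step 4 | 1-O-triethylsilyl ether of 9 | C1[C@H]([C@H]([C@@H](C[C@@]1(/C=C\CCCCCCCCCCCCCCCCC)O[Si](CC)(CC)CC)O)O2)OC(C)(C)2
F4 | step 7 | 5-O-benzoate of 10 (quinic numbering) | C1[C@H]([C@H]([C@@H](C[C@@]1(CCCCCCCCCCCCCCCCCCC)O)OC(=O)c3ccccc3)O2)OC(C)(C)2
F5 | step 7 | 5-O-benzoyl-1-nonadecylcyclohexane-1,3,4,5-tetrol (quinic numbering) | C1[C@H]([C@H]([C@@H](C[C@@]1(CCCCCCCCCCCCCCCCCCC)O)OC(=O)c2ccccc2)O)O
F6 | step 7 | 3,4-O-thiocarbonyl derivative of F5 | C1[C@H]([C@H]([C@@H](C[C@@]1(CCCCCCCCCCCCCCCCCCC)O)OC(=O)c3ccccc3)O2)OC(=S)2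
F7 | step 7 | (1R,5S)-5-hydroxy-5-nonadecylcyclohex-2-en-1-yl benzoate | C1C=C[C@@H](C[C@@]1(CCCCCCCCCCCCCCCCCCC)O)OC(=O)c2ccccc2
F8 | step 7 | (1R,5S)-5-nonadecylcyclohex-2-ene-1,5-diol | C1C=C[C@@H](C[C@@]1(CCCCCCCCCCCCCCCCCCC)O)O
F9 | step 8 | 3-O-acetate of 12 | C1[C@H](CC(=O)C[C@@]1(CCCCCCCCCCCCCCCCCCC)O)OC(C)=O
A1 | alternative 1 | 3-nonadecyl-3-(triethylsilyloxy)cyclobutanone | CCCCCCCCCCCCCCCCCCCC1(O[Si](CC)(CC)CC)CC(=O)C1
A2 | alternative 1 | acetylene | C#C
A3 | alternative 1 | triethylsilyl ether of the target | CCCCCCCCCCCCCCCCCCC[C@]1(O[Si](CC)(CC)CC)CC=CC(=O)C1
A4 | alternative 2 | 7-nonadecyl-1,4-dioxaspiro[4.5]dec-7-ene | CCCCCCCCCCCCCCCCCCCC1=CCCC2(C1)OCCO2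
A5 | alternative 2 | 7,8-epoxy-7-nonadecyl-1,4-dioxaspiro[4.5]decane, single enantiomer | CCCCCCCCCCCCCCCCCCC[C@@]12CC3(OCCO3)CC[C@@H]1O2
A6 | alternative 3 | (S)-malic acid | C([C@@H](C(=O)O)O)C(=O)O
A7 | alternative 3 | cis-2-tert-butyl-5-oxo-1,3-dioxolane-4-acetic acid (pivalaldehyde acetal of A6) | CC(C)(C)[C@H]1O[C@@H](CC(O)=O)C(=O)O1
A8 | alternative 3 | nonadecyl trifluoromethanesulfonate | CCCCCCCCCCCCCCCCCCCOS(=O)(=O)C(F)(F)F
A9 | alternative 3 | 2-tert-butyl-4-nonadecyl-5-oxo-1,3-dioxolane-4-acetic acid, chain trans to tert-butyl | CC(C)(C)[C@H]1O[C@@](CCCCCCCCCCCCCCCCCCC)(CC(O)=O)C(=O)O1
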